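**Plan**

Ring numbering used throughout: C1 carries CO2Me, C1=C2 is the olefin, C3 and C5 carry the ester oxygens, C4 the free hydroxyl, C6 is the CH2.
Retrosynthesis: C3–C4 is cut first (intramolecular α-acyloxyallylation of a C4 aldehyde), then C1=C2 (cross-metathesis), the O5 ester bond, and C5–C6 (Barbier allylation).
Enabling feature: C3 is allylic, lies γ to the C1 ester carbonyl and bears an acyloxy group, and its neighbour C4 is a free carbinol. An allylic gem-diester at C3 is therefore a latent γ-acyloxy dienolate (ionization by zerovalent palladium, reduction by InI). Its addition to the C4 aldehyde closes the ring and leaves one acyl group on O3 and a free hydroxyl on C4.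
Forward: a three-carbon chiral-pool aldehyde and a 2-(methoxycarbonyl)allyl unit give C4–C6 and C1; esterification places the O5 acyl group; cross-metathesis with an acrolein gem-diester brings C2 and C3; excision of the dioxolane unmasks the C4 aldehyde; the single carbocycle is closed last and the product of that step is the target.
Stereochemistry: C5 comes from Felkin–Anh addition under control of the glyceraldehyde centre, which is later excised; C4 and C3 are set in the ring closure by the C5 ester (Cornforth arrangement) and the (E)-enol ester geometry; the E acyl groups come with the acid.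

Key step: step 7

Remark: (E)-3-methylpent-2-enoic acid 1 is taken as a purchasable, geometrically pure acid; no step touches its double bond.

**Route**

Step 1
Reactants: 1 (E)-3-methylpent-2-enoic acid
Product: 2 (E)-3-methylpent-2-enoic anhydride
Conditions: DCC (0.5 equiv per acid), CH2Cl2, 0 °C to rt; filtration
Reagents that add atoms: (E)-3-methylpent-2-enoic acid (the second molecule of 1), CC/C(C)=C/C(=O)O
Why: Carbodiimide-mediated dehydration joins two molecules of the acid (DCC anhydride formation) under neutral conditions and should leave the trisubstituted E olefin untouched; no stereocentre is formed.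

Step 2
Reactants: 3 acrolein; 2 (E)-3-methylpent-2-enoic anhydride
Product: 4 prop-2-ene-1,1-diyl bis[(E)-3-methylpent-2-enoate]
Conditions: Sc(OTf)3 (2 mol%), CH2Cl2, 0 °C
Reagents that add atoms: none
Why: Lewis acid-catalysed 1,2-addition of an anhydride to an aldehyde (acylal formation) is general for enals and builds the allylic gem-diester that later serves as both leaving group and O3 ester; no stereocentre is formed.

Step 3
Reactants: 5 (S)-2,2-dimethyl-1,3-dioxolane-4-carbaldehyde; 6 methyl 2-(bromomethyl)acrylate
Product: 7 methyl (R)-4-[(S)-2,2-dimethyl-1,3-dioxolan-4-yl]-4-hydroxy-2-methylenebutanoate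
Conditions: In powder (1.2 equiv), THF/H2O 1:1, rt; neutral work-up, chromatography
Reagents that add atoms: none
Why: Indium-mediated Barbier allylation in water tolerates the ester and the acetal, and Felkin–Anh (non-chelated) addition to the α-alkoxy aldehyde should favour the anti adduct, which sets C5 as R under control of the dioxolane centre; the minor syn epimer is removed by chromatography.

Step 4
Reactants: 7 methyl (R)-4-[(S)-2,2-dimethyl-1,3-dioxolan-4-yl]-4-hydroxy-2-methylenebutanoate; 2 (E)-3-methylpent-2-enoic anhydride
Product: 8 methyl (R)-4-[(S)-2,2-dimethyl-1,3-dioxolan-4-yl]-2-methylene-4-{[(E)-3-methylpent-2-enoyl]oxy}butanoate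
Conditions: 2 (1.5 equiv), DMAP (0.1 equiv), pyridine, CH2Cl2, 0 °C to rt
Reagents that add atoms: none
Why: DMAP-catalysed acylation of the secondary alcohol by the anhydride (nucleophilic acyl-transfer catalysis) installs the O5 ester without touching C5 and removes the hydroxyl that could lactonize onto the methyl ester.

Step 5
Reactants: 8 methyl (R)-4-[(S)-2,2-dimethyl-1,3-dioxolan-4-yl]-2-methylene-4-{[(E)-3-methylpent-2-enoyl]oxy}butanoate; 4 prop-2-ene-1,1-diyl bis[(E)-3-methylpent-2-enoate]
Product: 9 methyl (E)-2-[(R)-2-[(S)-2,2-dimethyl-1,3-dioxolan-4-yl]-2-{[(E)-3-methylpent-2-enoyl]oxy}ethyl]-4,4-bis{[(E)-3-methylpent-2-enoyl]oxy}but-2-enoate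
Conditions: second-generation Hoveyda–Grubbs catalyst (5–10 mol%, in portions), 4 (3 equiv), CH2Cl2, 40 °C
Reagents that add atoms: none
Why: Olefin cross-metathesis between a 1,1-disubstituted acrylate, which does not homodimerize, and an excess of the terminal olefin 4 should give the trisubstituted enoate (E expected, but either isomer serves later); no stereocentre is formed.

Step 6
Reactants: 9 methyl (E)-2-[(R)-2-[(S)-2,2-dimethyl-1,3-dioxolan-4-yl]-2-{[(E)-3-methylpent-2-enoyl]oxy}ethyl]-4,4-bis{[(E)-3-methylpent-2-enoyl]oxy}but-2-enoate
Product: 11 methyl (E)-4,4-bis{[(E)-3-methylpent-2-enoyl]oxy}-2-[(R)-2-{[(E)-3-methylpent-2-enoyl]oxy}-3-oxopropyl]but-2-enoate, via diol 10 (not isolated)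
Conditions: H5IO6 (1.5 equiv), EtOAc, 0 °C to rt; aqueous wash, used crude
Reagents that add atoms: none
Why: Periodic acid hydrolyses the terminal acetonide and cleaves the liberated glycol 10 in one flask (oxidative glycol cleavage), conditions under which the esters, the gem-diester and the C5 centre (no base present) should survive; the old glyceraldehyde stereocentre becomes the aldehyde carbon C4.

Step 7
Reactants: 11 methyl (E)-4,4-bis{[(E)-3-methylpent-2-enoyl]oxy}-2-[(R)-2-{[(E)-3-methylpent-2-enoyl]oxy}-3-oxopropyl]but-2-enoate
Product: 13 methyl (3R,4S,5R)-4-hydroxy-3,5-bis{[(E)-3-methylpent-2-enoyl]oxy}cyclohex-1-ene-1-carboxylate, via indium dienolate 12 (not isolated)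
Conditions: Pd(PPh3)4 (5 mol%), InI (1.5 equiv), degassed THF (0.01 M), 0 °C to rt; pH 7 phosphate buffer at 0 °C
Reagents that add atoms: indium monoiodide, [In]I (its atoms are held only in 12 and are lost on work-up)
Why: Proposed new method: zerovalent palladium should ionize one carboxylate of the allylic gem-diester at C3 to an acyloxy-substituted η3-allylpalladium, which InI reduces by reductive transmetalation to the indium dienolate 12; its γ-carbon C3 then adds to the tethered C4 aldehyde, α-attack being excluded because it would give a cyclobutane. The closest known reaction types are the palladium-catalysed, indium monoiodide-mediated umpolung allylation of aldehydes with allylic esters, the indium- or zinc-mediated α-acyloxyallylation with 3-bromopropenyl esters and the iridium-catalysed acyloxyallylation with allylic gem-dicarboxylates, all intermolecular and none with an ester on the allyl terminus. The cyclohexene closes in a 6-(enolendo)-exo-trig vinylogous aldol mode through an open, chair-like transition state, because the C5–C6 tether occupies the site over C1 and so keeps the metal of the dienolate away from the aldehyde oxygen; since the C1–C2 bond of 12 is single, either olefin isomer of 11 can reach the reactive conformer. C4 is controlled by the existing C5 ester: its C–O bond should lie antiperiplanar to the C4=O bond, which is activated by trivalent indium (Cornforth-type dipole minimization), so that both oxygens are axial in the forming ring and the 4,5-trans relation results. C3 is controlled by the enol ester geometry: the acyloxy group should sit syn in the allyl complex because an anti site at C1 is already occupied, which gives the (E)-enol ester, and its oxygen then takes the equatorial site at C3 on the same ring face as the axial carbonyl oxygen (synclinal to C2=C3), which is the 3,4-cis relation. The step needs chemoselective ionization, secured because only the gem-diester is allylic (the C5 ester is homoallylic), and a cold neutral quench to prevent acyl migration onto the new hydroxyl.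

**Compound list**

1 | (E)-3-methylpent-2-enoic acid | CC/C(C)=C/C(=O)O | starting material
2 | (E)-3-methylpent-2-enoic anhydride | CC/C(C)=C/C(=O)OC(=O)/C=C(\C)CC | intermediate
3 | acrolein | C=CC=O | starting material
4 | prop-2-ene-1,1-diyl bis[(E)-3-methylpent-2-enoate] | C=CC(OC(=O)/C=C(\C)CC)OC(=O)/C=C(\C)CC | intermediate
5 | (S)-2,2-dimethyl-1,3-dioxolane-4-carbaldehyde | O=C[C@@H]1COC(C)(C)O1 | starting material
6 | methyl 2-(bromomethyl)acrylate | C=C(CBr)C(=O)OC | starting material
7 | methyl (R)-4-[(S)-2,2-dimethyl-1,3-dioxolan-4-yl]-4-hydroxy-2-methylenebutanoate | C=C(C[C@@H](O)[C@@H]1COC(C)(C)O1)C(=O)OC | intermediate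
8 | methyl (R)-4-[(S)-2,2-dimethyl-1,3-dioxolan-4-yl]-2-methylene-4-{[(E)-3-methylpent-2-enoyl]oxy}butanoate | C=C(C[C@@H](OC(=O)/C=C(\C)CC)[C@@H]1COC(C)(C)O1)C(=O)OC | intermediate
9 | methyl (E)-2-[(R)-2-[(S)-2,2-dimethyl-1,3-dioxolan-4-yl]-2-{[(E)-3-methylpent-2-enoyl]oxy}ethyl]-4,4-bis{[(E)-3-methylpent-2-enoyl]oxy}but-2-enoate | COC(=O)/C(C[C@@H](OC(=O)/C=C(\C)CC)[C@@H]1COC(C)(C)O1)=C/C(OC(=O)/C=C(\C)CC)OC(=O)/C=C(\C)CC | intermediate
10 | methyl (E)-2-[(2R,3S)-3,4-dihydroxy-2-{[(E)-3-methylpent-2-enoyl]oxy}butyl]-4,4-bis{[(E)-3-methylpent-2-enoyl]oxy}but-2-enoate (not isolated) | OC[C@H](O)[C@H](OC(=O)/C=C(\C)CC)C/C(C(=O)OC)=C\C(OC(=O)/C=C(\C)CC)OC(=O)/C=C(\C)CC | intermediate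
11 | methyl (E)-4,4-bis{[(E)-3-methylpent-2-enoyl]oxy}-2-[(R)-2-{[(E)-3-methylpent-2-enoyl]oxy}-3-oxopropyl]but-2-enoate | O=C[C@H](OC(=O)/C=C(\C)CC)C/C(C(=O)OC)=C\C(OC(=O)/C=C(\C)CC)OC(=O)/C=C(\C)CC | intermediate
12 | indium dienolate of 11: O-bound iodo[(E)-3-methylpent-2-enoato]indium ketene acetal, (E)-enol ester at C2=C3, (R) at C5, ketene acetal geometry not defined (not isolated) | COC(O[In](I)OC(=O)/C=C(\C)CC)=C(C[C@@H](OC(=O)/C=C(\C)CC)C=O)/C=C/OC(=O)/C=C(\C)CC | intermediate
13 | methyl (3R,4S,5R)-4-hydroxy-3,5-bis{[(E)-3-methylpent-2-enoyl]oxy}cyclohex-1-ene-1-carboxylate | CC/C(C)=C/C(=O)O[C@@H]1C=C(C(=O)OC)C[C@@H](OC(=O)/C=C(\C)CC)[C@@H]1O | target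

**Step count and risks**

Total step count: 7 (steps 1 and 2 prepare the acylating agent and the metathesis partner).
Longest linear sequence: 5 steps (steps 3 to 7).

Step 7 (Proposed new method). The indium dienolate may be protonated, or the allyl complex may eliminate to a 1-acyloxydiene, before ring closure. The aldehyde may instead react through the arrangement with an equatorial carbonyl oxygen (C5–O antiperiplanar to the incoming carbon), which with the (E)-enol ester would invert the C3–C4 relation; facial selectivity at the enol ester may therefore be poor. The new C4 alkoxide may also take an acyl group from O3 or O5 (acyl migration). The fallback uses known chemistry, sets out from 8 and returns at 13. The dioxolane of 8 is cleaved with H5IO6 as in step 6 to the aldehyde methyl (R)-2-methylene-4-{[(E)-3-methylpent-2-enoyl]oxy}-5-oxopentanoate F1. F1 is coupled with gem-diester 4 by the known intermolecular iridium-catalysed transfer-hydrogenative α-acyloxyallylation of aldehydes ([Ir(cod)Cl]2, a SEGPHOS ligand, 4-cyano-3-nitrobenzoic acid, catalytic Cs2CO3, 2-propanol as reductant, THF, 90 °C). That reaction is anti-selective between the new carbinol and the new ester carbon, which is the 3,4-cis relation once the ring is closed, and the ligand enantiomer is chosen to impose the C4 configuration against the Felkin–Anh preference of the substrate. It should give the diene methyl (4R,5S,6R)-5-hydroxy-2-methylene-4,6-bis{[(E)-3-methylpent-2-enoyl]oxy}oct-7-enoate F2. Ring-closing metathesis of F2 (second-generation Grubbs catalyst, CH2Cl2, 40 °C) then forms C1=C2 and gives 13.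

Step 5. The hindered 1,1-disubstituted acrylate may turn over slowly while 4 homodimerizes, so that the ruthenium carbene is consumed in unproductive cycles. The fallback replaces metathesis by carbonyl olefination, sets out from 7 and returns at 9. Alcohol 7 is silylated (Et3SiCl, imidazole, CH2Cl2) to methyl (R)-4-[(S)-2,2-dimethyl-1,3-dioxolan-4-yl]-2-methylene-4-(triethylsilyloxy)butanoate F3. Its only olefin is ozonized (O3, CH2Cl2, −78 °C; PPh3) to the α-keto ester methyl (R)-4-[(S)-2,2-dimethyl-1,3-dioxolan-4-yl]-2-oxo-4-(triethylsilyloxy)butanoate F4. Wittig reaction of the activated ketone with (triphenylphosphoranylidene)acetaldehyde (toluene, rt to 50 °C) should give the enal methyl (E)-2-[(R)-2-[(S)-2,2-dimethyl-1,3-dioxolan-4-yl]-2-(triethylsilyloxy)ethyl]-4-oxobut-2-enoate F5; either olefin isomer serves. Treatment of F5 with anhydride 2 and catalytic Sc(OTf)3 (MeCN, −20 to 0 °C) should convert the aldehyde into the gem-diester and, in the same flask, exchange the labile silyl ether for the ester (direct silyl ether to ester conversion), giving 9.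

Step 3. Facial selectivity in the addition to the α-alkoxy aldehyde may be poor, so that anti and syn adducts form in comparable amounts; the γ-hydroxy ester may also lactonize on handling. The fallback makes the C5 configuration independent of facial selectivity, sets out from 5 (with 6) and returns at 8. The syn epimer methyl (S)-4-[(S)-2,2-dimethyl-1,3-dioxolan-4-yl]-4-hydroxy-2-methylenebutanoate F6, separated from 7, is esterified with acid 1 under Mitsunobu conditions (PPh3, DIAD, THF, 0 °C). This inverts the carbinol centre and delivers 8 directly, so both epimers converge.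

**Further compounds**

F1 | step 7 | methyl (R)-2-methylene-4-{[(E)-3-methylpent-2-enoyl]oxy}-5-oxopentanoate | O=C[C@H](OC(=O)/C=C(\C)CC)CC(=C)C(=O)OC
F2 | step 7 | methyl (4R,5S,6R)-5-hydroxy-2-methylene-4,6-bis{[(E)-3-methylpent-2-enoyl]oxy}oct-7-enoate | C=C[C@@H](OC(=O)/C=C(\C)CC)[C@@H](O)[C@H](OC(=O)/C=C(\C)CC)CC(=C)C(=O)OC
F3 | step 5 | methyl (R)-4-[(S)-2,2-dimethyl-1,3-dioxolan-4-yl]-2-methylene-4-(triethylsilyloxy)butanoate | C=C(C[C@@H](O[Si](CC)(CC)CC)[C@@H]1COC(C)(C)O1)C(=O)OC
F4 | step 5 | methyl (R)-4-[(S)-2,2-dimethyl-1,3-dioxolan-4-yl]-2-oxo-4-(triethylsilyloxy)butanoate | O=C(C[C@@H](O[Si](CC)(CC)CC)[C@@H]1COC(C)(C)O1)C(=O)OC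
F5 | step 5 | methyl (E)-2-[(R)-2-[(S)-2,2-dimethyl-1,3-dioxolan-4-yl]-2-(triethylsilyloxy)ethyl]-4-oxobut-2-enoate | O=C/C=C(\C[C@@H](O[Si](CC)(CC)CC)[C@@H]1COC(C)(C)O1)C(=O)OC
F6 | step 3 | methyl (S)-4-[(S)-2,2-dimethyl-1,3-dioxolan-4-yl]-4-hydroxy-2-methylenebutanoate | C=C(C[C@H](O)[C@@H]1COC(C)(C)O1)C(=O)OC
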